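The cyclohexane of metachromin H carries a quaternary C1 (methyl plus side chain), an exocyclic methylene on C2 and a C3 methine whose methyl is cis to the C1 chain across sp2 C2. This is exploited by disconnecting C2–C3 and C1–C6 in a Diels–Alder sense: a cyclopentenone β-keto ester (ring ketone, ester on the α-carbon, methyl on the β-carbon) adds (E)-penta-1,3-diene ketone-endo under the chiral Lewis acid [Cu(t-Bu-box)](SbF6)2, closing the ring and fixing both stereocentres, plus a sacrificial third, at once. The five-membered ring is later opened by Grob fragmentation, unveiling the C2 methylene and a chain methyl ketone, which is homologated and joined to the quinone.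

Key step: step 3

Assumption: the catalyst distinguishes the enantiofaces of keto ester 3 by binding it as a square-planar chelate; whichever ligand enantiomer gives adduct 5 is meant.
Convention: for compounds 5–9 the hydrindane locants of adduct 5 (C1–C7a) are kept.

Step 1
Reactants: 1 3-methylcyclopent-2-en-1-one
Product: 2 2-iodo-3-methylcyclopent-2-en-1-one
Conditions: I2 (1.5 equiv), K2CO3, DMAP (0.2 equiv), THF–H2O (1:1), rt
Reagents that add atoms: iodine, II
Why: Baylis–Hillman-type α-iodination of an enone (reversible conjugate addition of DMAP, iodination of the enolate, elimination), in the aqueous carbonate variant suited to β-substituted cyclopentenones.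

Step 2
Reactants: 2 2-iodo-3-methylcyclopent-2-en-1-one
Product: 3 methyl 2-methyl-5-oxocyclopent-1-ene-1-carboxylate
Conditions: CO (1 atm), Pd(PPh3)4 (5 mol %), Et3N, MeOH, 60 °C
Reagents that add atoms: carbon monoxide, [C-]#[O+]; methanol, CO
Why: Palladium-catalysed alkoxycarbonylation of a vinyl iodide (oxidative addition to zerovalent palladium, CO insertion, methanolysis of the acylpalladium), for which α-iodoenones are good substrates.

Step 3
Reactants: 3 methyl 2-methyl-5-oxocyclopent-1-ene-1-carboxylate; 4 (E)-penta-1,3-diene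
Product: 5 methyl (3aS,4R,7aS)-4,7a-dimethyl-3-oxo-1,2,3,4,7,7a-hexahydro-3aH-indene-3a-carboxylate (cis-fused; C4 methyl on the side of ketone carbon C3, anti to the ester)
Conditions: [Cu(t-Bu-box)](SbF6)2 (10 mol %; the enantiomer that delivers the (3aS,4R,7aS) adduct, from CuCl2, AgSbF6 and 2,2'-(propane-2,2-diyl)bis(4-tert-butyl-4,5-dihydro-1,3-oxazole)), 4 (5 equiv), CH2Cl2, 0 °C to rt
Reagents that add atoms: none
Why: Proposed new method: chelation of the ketone and ester oxygens of 3 to the dicationic divalent copper centre should lower the LUMO of the tetrasubstituted alkene enough for a concerted, asynchronous, suprafacial [4+2] addition of 4, the closest known reaction types being Lewis-acid-promoted Diels–Alder additions of 2-alkoxycarbonylcycloalkenones to 1-substituted dienes and Cu(OTf)2– or Cu(SbF6)2–bis(oxazoline)-catalysed cycloadditions of chelating dienophiles, neither of which has been shown enantioselectively on a β-methyl keto ester of this kind. The cyclohexene ring closes by intermolecular [4+2] cycloaddition, both σ-bonds (C3a–C4 and C7–C7a) forming on one face of each component. C3a and C7a are set cis because the dienophile geometry is locked in the five-membered ring and is transferred suprafacially, and C4 is set relative to them by the ketone-endo transition state, which places the diene methyl on the side of C3 and anti to the ester. The absolute configuration is controlled by the tert-butyl groups of the ligand, which in a square-planar chelate model block the quadrant a ketone-endo diene would need on one face, the enantiomer being chosen to leave the Re face of the ester-bearing carbon open. The step needs ortho regiochemistry, secured by matching the large LUMO coefficient at the β-carbon of 3 with the large HOMO coefficient at the unsubstituted terminus of 4, and ketone-endo over ester-endo selectivity, secured by the rigid s-trans ring carbonyl lying under the diene while the bulkier ester stays exo. The hexafluoroantimonate complex is chosen over the triflate because its weakly coordinating anion gives the stronger Lewis acid that a hindered dienophile and an unactivated diene demand.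

Step 4
Reactants: 5 methyl (3aS,4R,7aS)-4,7a-dimethyl-3-oxo-1,2,3,4,7,7a-hexahydro-3aH-indene-3a-carboxylate
Product: 6 methyl (3aS,4R,7aR)-4,7a-dimethyl-3-oxooctahydro-3aH-indene-3a-carboxylate (same spatial arrangement as 5; the 7a descriptor changes only through priorities)
Conditions: H2 (1 atm), PtO2 (5 mol %), EtOAc, rt
Reagents that add atoms: none
Why: Heterogeneous catalytic hydrogenation of an unhindered cis-disubstituted cyclohexene, with platinum chosen over palladium because it hardly migrates double bonds, so the allylic C4 stereocentre is not put at risk and no new stereocentre forms.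

Step 5
Reactants: 6 methyl (3aS,4R,7aR)-4,7a-dimethyl-3-oxooctahydro-3aH-indene-3a-carboxylate
Product: 7 methyl 3-hydroxy-3,4,7a-trimethyloctahydro-3aH-indene-3a-carboxylate (C3a, C4, C7a as in 6; C3 tertiary alcohol, either epimer)
Conditions: MeLi (1.5 equiv), anhydrous CeCl3 (1.6 equiv), THF, −78 °C; sat. aq NH4Cl at −78 °C
Reagents that add atoms: methyllithium, [Li]C
Why: Organocerium 1,2-addition to a ketone, in which the weakly basic, oxophilic MeCeCl2 should add to the hindered cyclopentanone in preference to enolisation or attack on the quaternary ester, the cold quench guarding the β-alkoxy ester against retro-aldol cleavage; the C3 configuration is uncontrolled and is erased in step 8.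

Step 6
Reactants: 7 methyl 3-hydroxy-3,4,7a-trimethyloctahydro-3aH-indene-3a-carboxylate
Product: 8 3a-(hydroxymethyl)-3,4,7a-trimethyloctahydro-1H-inden-3-ol (1,3-diol; ring stereocentres unchanged)
Conditions: LiAlH4 (3 equiv), THF, 0 °C to reflux; H2O, 15% aq NaOH, H2O work-up
Reagents that add atoms: none
Why: LiAlH4 reduction of an ester to the primary alcohol, in which the tertiary alkoxide is a spectator and no stereocentre is touched.

Step 7
Reactants: 8 3a-(hydroxymethyl)-3,4,7a-trimethyloctahydro-1H-inden-3-ol
Product: 9 (3-hydroxy-3,4,7a-trimethyloctahydro-3aH-inden-3a-yl)methyl methanesulfonate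
Conditions: MsCl (1.1 equiv), Et3N, CH2Cl2, −20 to 0 °C
Reagents that add atoms: methanesulfonyl chloride, CS(=O)(=O)Cl
Why: Chemoselective sulfonylation, the primary hydroxyl being mesylated far faster than the tertiary one at low temperature with one equivalent of reagent.

Step 8
Reactants: 9 (3-hydroxy-3,4,7a-trimethyloctahydro-3aH-inden-3a-yl)methyl methanesulfonate
Product: 10 4-[(1R,3R)-1,3-dimethyl-2-methylidenecyclohexyl]butan-2-one
Conditions: KOt-Bu (1.2 equiv), THF, 0 °C
Reagents that add atoms: none
Why: Grob fragmentation of a 1,3-diol monosulfonate, in which the tertiary alkoxide breaks the C3–C3a bond anti-periplanar to the freely rotating CH2–OMs bond and so releases the ring methylene and the chain methyl ketone together, while the neopentyl carbon disfavours the competing oxetane closure and neither ring stereocentre is involved.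

Step 9
Reactants: 10 4-[(1R,3R)-1,3-dimethyl-2-methylidenecyclohexyl]butan-2-one
Product: 11 ethyl (2E)-5-[(1R,3R)-1,3-dimethyl-2-methylidenecyclohexyl]-3-methylpent-2-enoate
Conditions: (EtO)2P(O)CH2CO2Et (2 equiv), NaH, THF, 0 to 50 °C
Reagents that add atoms: triethyl phosphonoacetate, CCOC(=O)CP(=O)(OCC)OCC
Why: Horner–Wadsworth–Emmons olefination of a methyl ketone, whose reversible addition step should favour the (E)-enoate with the larger ketone substituent trans to the ester, the minor (Z)-isomer to be removed by chromatography.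

Step 10
Reactants: 11 ethyl (2E)-5-[(1R,3R)-1,3-dimethyl-2-methylidenecyclohexyl]-3-methylpent-2-enoate
Product: 12 (2E)-5-[(1R,3R)-1,3-dimethyl-2-methylidenecyclohexyl]-3-methylpent-2-en-1-ol
Conditions: i-Bu2AlH (2.5 equiv), CH2Cl2, −78 °C; aq potassium sodium tartrate
Reagents that add atoms: none
Why: 1,2-Reduction of an α,β-unsaturated ester with i-Bu2AlH to the allylic alcohol, which leaves the alkene geometry and the exocyclic methylene untouched.

Step 11
Reactants: 12 (2E)-5-[(1R,3R)-1,3-dimethyl-2-methylidenecyclohexyl]-3-methylpent-2-en-1-ol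
Product: 13 (1R,3R)-1-[(3E)-5-bromo-3-methylpent-3-en-1-yl]-1,3-dimethyl-2-methylidenecyclohexane
Conditions: CBr4 (1.2 equiv), PPh3 (1.3 equiv), CH2Cl2, 0 °C
Reagents that add atoms: carbon tetrabromide, BrC(Br)(Br)Br
Why: Appel bromination, an SN2 displacement of the alkoxyphosphonium under neutral conditions, which avoids the acid that could move the exocyclic double bond into the ring or scramble the allylic system.

Step 12
Reactants: 13 (1R,3R)-1-[(3E)-5-bromo-3-methylpent-3-en-1-yl]-1,3-dimethyl-2-methylidenecyclohexane; 14 1,2,4,5-tetramethoxybenzene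
Product: 17 3-{(2E)-5-[(1R,3R)-1,3-dimethyl-2-methylidenecyclohexyl]-3-methylpent-2-en-1-yl}-1,2,4,5-tetramethoxybenzene, via (2,3,5,6-tetramethoxyphenyl)lithium 15 (not isolated), via (2,3,5,6-tetramethoxyphenyl)copper 16 (not isolated)
Conditions: 14 (1.5 equiv), n-BuLi (1.4 equiv), TMEDA, THF, 0 °C; CuBr·SMe2 (1.4 equiv), −40 °C; then 13, −40 °C to rt
Reagents that add atoms: none
Why: Directed ortho-lithiation at the ring CH flanked by two methoxy groups, transmetalation to the arylcopper and copper-mediated SN2 allylation of a primary γ,γ-disubstituted allylic bromide, in which attack at the unhindered α-carbon keeps the (E)-geometry.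

Step 13
Reactants: 17 3-{(2E)-5-[(1R,3R)-1,3-dimethyl-2-methylidenecyclohexyl]-3-methylpent-2-en-1-yl}-1,2,4,5-tetramethoxybenzene
Product: 18 3-{(2E)-5-[(1R,3R)-1,3-dimethyl-2-methylidenecyclohexyl]-3-methylpent-2-en-1-yl}-2,5-dimethoxycyclohexa-2,5-diene-1,4-dione
Conditions: (NH4)2Ce(NO3)6 (2.5 equiv), MeCN–H2O (2:1), 0 °C
Reagents that add atoms: water, O
Why: Oxidative demethylation of a para-dimethoxyarene by tetravalent cerium to the para-quinone, a short cold treatment that isolated alkenes, including an exocyclic methylene, are expected to survive.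

Step 14
Reactants: 18 3-{(2E)-5-[(1R,3R)-1,3-dimethyl-2-methylidenecyclohexyl]-3-methylpent-2-en-1-yl}-2,5-dimethoxycyclohexa-2,5-diene-1,4-dione
Product: 19 3-{(2E)-5-[(1R,3R)-1,3-dimethyl-2-methylidenecyclohexyl]-3-methylpent-2-en-1-yl}-2-hydroxy-5-methoxycyclohexa-2,5-diene-1,4-dione
Conditions: KOH (1 M aq), MeOH, rt; then dilute HCl
Reagents that add atoms: potassium hydroxide, [K+].[OH-]
Why: Addition–elimination saponification of a vinylogous ester, in which hydroxide should replace the methoxy group flanked by the alkyl chain, as is usual for 3-alkyl-2,5-dimethoxybenzoquinones, and the resulting vinylogous carboxylate is deactivated toward a second hydrolysis.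

Step 15
Reactants: 19 3-{(2E)-5-[(1R,3R)-1,3-dimethyl-2-methylidenecyclohexyl]-3-methylpent-2-en-1-yl}-2-hydroxy-5-methoxycyclohexa-2,5-diene-1,4-dione; 20 3-methylbutan-1-amine
Product: 21 metachromin H, 3-{(2E)-5-[(1R,3R)-1,3-dimethyl-2-methylidenecyclohexyl]-3-methylpent-2-en-1-yl}-2-hydroxy-5-[(3-methylbutyl)amino]cyclohexa-2,5-diene-1,4-dione
Conditions: 20 (3 equiv), EtOH, rt; dilute aq citric acid wash
Reagents that add atoms: none
Why: Addition–elimination of a primary amine at the remaining vinylogous ester carbon (aminolysis of a methoxyquinone to the vinylogous amide), the only electrophilic site left once the hydroxyquinone is deprotonated.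

Compound list
1 | 3-methylcyclopent-2-en-1-one | CC1=CC(=O)CC1 | starting material
2 | 2-iodo-3-methylcyclopent-2-en-1-one | CC1=C(I)C(=O)CC1 | intermediate
3 | methyl 2-methyl-5-oxocyclopent-1-ene-1-carboxylate | COC(=O)C1=C(C)CCC1=O | intermediate
4 | (E)-penta-1,3-diene | C=C/C=C/C | starting material
5 | methyl (3aS,4R,7aS)-4,7a-dimethyl-3-oxo-1,2,3,4,7,7a-hexahydro-3aH-indene-3a-carboxylate | COC(=O)[C@@]12[C@H](C)C=CC[C@]1(C)CCC2=O | intermediate
6 | methyl (3aS,4R,7aR)-4,7a-dimethyl-3-oxooctahydro-3aH-indene-3a-carboxylate | COC(=O)[C@@]12[C@H](C)CCC[C@]1(C)CCC2=O | intermediate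
7 | methyl 3-hydroxy-3,4,7a-trimethyloctahydro-3aH-indene-3a-carboxylate (C3 epimers) | COC(=O)[C@@]12[C@H](C)CCC[C@]1(C)CCC2(C)O | intermediate
8 | 3a-(hydroxymethyl)-3,4,7a-trimethyloctahydro-1H-inden-3-ol | OC[C@@]12[C@H](C)CCC[C@]1(C)CCC2(C)O | intermediate
9 | (3-hydroxy-3,4,7a-trimethyloctahydro-3aH-inden-3a-yl)methyl methanesulfonate | CS(=O)(=O)OC[C@@]12[C@H](C)CCC[C@]1(C)CCC2(C)O | intermediate
10 | 4-[(1R,3R)-1,3-dimethyl-2-methylidenecyclohexyl]butan-2-one | C=C1[C@H](C)CCC[C@]1(C)CCC(C)=O | intermediate
11 | ethyl (2E)-5-[(1R,3R)-1,3-dimethyl-2-methylidenecyclohexyl]-3-methylpent-2-enoate | C=C1[C@H](C)CCC[C@]1(C)CC/C(C)=C/C(=O)OCC | intermediate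
12 | (2E)-5-[(1R,3R)-1,3-dimethyl-2-methylidenecyclohexyl]-3-methylpent-2-en-1-ol | C=C1[C@H](C)CCC[C@]1(C)CC/C(C)=C/CO | intermediate
13 | (1R,3R)-1-[(3E)-5-bromo-3-methylpent-3-en-1-yl]-1,3-dimethyl-2-methylidenecyclohexane | C=C1[C@H](C)CCC[C@]1(C)CC/C(C)=C/CBr | intermediate
14 | 1,2,4,5-tetramethoxybenzene | COc1cc(OC)c(OC)cc1OC | starting material
15 | (2,3,5,6-tetramethoxyphenyl)lithium | [Li]c1c(OC)c(OC)cc(OC)c1OC | intermediate (not isolated)
16 | (2,3,5,6-tetramethoxyphenyl)copper | [Cu]c1c(OC)c(OC)cc(OC)c1OC | intermediate (not isolated)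
17 | 3-{(2E)-5-[(1R,3R)-1,3-dimethyl-2-methylidenecyclohexyl]-3-methylpent-2-en-1-yl}-1,2,4,5-tetramethoxybenzene | C=C1[C@H](C)CCC[C@]1(C)CC/C(C)=C/Cc1c(OC)c(OC)cc(OC)c1OC | intermediate
18 | 3-{(2E)-5-[(1R,3R)-1,3-dimethyl-2-methylidenecyclohexyl]-3-methylpent-2-en-1-yl}-2,5-dimethoxycyclohexa-2,5-diene-1,4-dione | C=C1[C@H](C)CCC[C@]1(C)CC/C(C)=C/CC1=C(OC)C(=O)C=C(OC)C1=O | intermediate
19 | 3-{(2E)-5-[(1R,3R)-1,3-dimethyl-2-methylidenecyclohexyl]-3-methylpent-2-en-1-yl}-2-hydroxy-5-methoxycyclohexa-2,5-diene-1,4-dione | C=C1[C@H](C)CCC[C@]1(C)CC/C(C)=C/CC1=C(O)C(=O)C=C(OC)C1=O | intermediate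
20 | 3-methylbutan-1-amine | CC(C)CCN | starting material
21 | metachromin H | C=C1[C@H](C)CCC[C@]1(C)CC/C(C)=C/CC1=C(O)C(=O)C=C(NCCC(C)C)C1=O | target

Total step count: 15. Longest linear sequence: 15 steps (1 to 21); 4, 14 and 20 enter as purchased materials.

Steps most likely to fail

Step 3. The tetrasubstituted alkene may react too slowly with a simple diene, the diene may oligomerise at the cationic copper centre, or enantioface and ketone-endo discrimination may be poor. The fallback sets out from 2 and uses a covalently bound auxiliary with an achiral Lewis acid. Carbonylation of 2 with (−)-8-phenylmenthol in place of methanol (CO, Pd(PPh3)4, Et3N, toluene, 80 °C) would give (1R,2S,5R)-5-methyl-2-(2-phenylpropan-2-yl)cyclohexyl 2-methyl-5-oxocyclopent-1-ene-1-carboxylate F1. SnCl4 (Et2O, 0 °C) would then promote the cycloaddition with 4, a known reaction type for this dienophile class. The diastereomeric adducts would be separated by chromatography or crystallisation to give 8-phenylmenthyl (3aS,4R,7aS)-4,7a-dimethyl-3-oxo-1,2,3,4,7,7a-hexahydro-3aH-indene-3a-carboxylate F2, so the auxiliary serves as a resolving handle even if its facial bias is modest. Hydrogenation (H2, PtO2) would give 8-phenylmenthyl (3aS,4R,7aR)-4,7a-dimethyl-3-oxooctahydro-3aH-indene-3a-carboxylate F3, and MeLi–CeCl3 addition would give 8-phenylmenthyl 3-hydroxy-3,4,7a-trimethyloctahydro-3aH-indene-3a-carboxylate F4. LiAlH4 reduction, which releases the auxiliary, comes back to the route at 8.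

Step 5. The β-alkoxy ester may fragment by retro-aldol cleavage, addition to the hindered enolisable ketone may stall, or the ester may be attacked. The fallback sets out from 6 and installs the methyl group after the fragmentation. LiAlH4 would reduce ketone and ester together to 3a-(hydroxymethyl)-4,7a-dimethyloctahydro-1H-inden-3-ol F5. Selective sulfonylation of the primary hydroxyl (TsCl, pyridine, 0 °C) would give (3-hydroxy-4,7a-dimethyloctahydro-3aH-inden-3a-yl)methyl 4-methylbenzenesulfonate F6. KOt-Bu would trigger the same Grob fragmentation, now to 3-[(1R,3R)-1,3-dimethyl-2-methylidenecyclohexyl]propanal F7. MeMgBr addition would give 4-[(1R,3R)-1,3-dimethyl-2-methylidenecyclohexyl]butan-2-ol F8, and Dess–Martin oxidation comes back to the route at 10.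

Step 9. Geometric control may be insufficient in the olefination of a methyl ketone whose two substituents differ little in size, and the isomers may be hard to separate. The fallback sets out from 10 and builds the trisubstituted alkene by syn-carbometalation. Kinetic enolisation toward the methyl group (LiN(i-Pr)2, THF, −78 °C) and trapping with ClP(O)(OEt)2 would give diethyl 4-[(1R,3R)-1,3-dimethyl-2-methylidenecyclohexyl]but-1-en-2-yl phosphate F9. Further LiN(i-Pr)2 would eliminate it to (1R,3R)-1-(but-3-yn-1-yl)-1,3-dimethyl-2-methylidenecyclohexane F10. Zirconium-catalysed methylalumination (Negishi carboalumination; AlMe3, Cp2ZrCl2 cat., CH2Cl2) would add methyl and aluminium syn across the alkyne to [(1E)-4-[(1R,3R)-1,3-dimethyl-2-methylidenecyclohexyl]-2-methylbut-1-en-1-yl]dimethylalumane F11; the hindered 1,1-disubstituted methylene should not react. Activation with n-BuLi and trapping with paraformaldehyde comes back to the route at 12 as the (E)-isomer only, bypassing step 10 as well.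

Further compounds
F1 | step 3 | (1R,2S,5R)-5-methyl-2-(2-phenylpropan-2-yl)cyclohexyl 2-methyl-5-oxocyclopent-1-ene-1-carboxylate | CC(C)(c1ccccc1)[C@@H]1CC[C@@H](C)C[C@H]1OC(=O)C1=C(C)CCC1=O
F2 | step 3 | 8-phenylmenthyl (3aS,4R,7aS)-4,7a-dimethyl-3-oxo-1,2,3,4,7,7a-hexahydro-3aH-indene-3a-carboxylate | CC(C)(c1ccccc1)[C@@H]1CC[C@@H](C)C[C@H]1OC(=O)[C@@]12[C@H](C)C=CC[C@]1(C)CCC2=O
F3 | step 3 | 8-phenylmenthyl (3aS,4R,7aR)-4,7a-dimethyl-3-oxooctahydro-3aH-indene-3a-carboxylate | CC(C)(c1ccccc1)[C@@H]1CC[C@@H](C)C[C@H]1OC(=O)[C@@]12[C@H](C)CCC[C@]1(C)CCC2=O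
F4 | step 3 | 8-phenylmenthyl 3-hydroxy-3,4,7a-trimethyloctahydro-3aH-indene-3a-carboxylate | CC(C)(c1ccccc1)[C@@H]1CC[C@@H](C)C[C@H]1OC(=O)[C@@]12[C@H](C)CCC[C@]1(C)CCC2(C)O
F5 | step 5 | 3a-(hydroxymethyl)-4,7a-dimethyloctahydro-1H-inden-3-ol | OC[C@@]12[C@H](C)CCC[C@]1(C)CCC2O
F6 | step 5 | (3-hydroxy-4,7a-dimethyloctahydro-3aH-inden-3a-yl)methyl 4-methylbenzenesulfonate | Cc1ccc(cc1)S(=O)(=O)OC[C@@]12[C@H](C)CCC[C@]1(C)CCC2O
F7 | step 5 | 3-[(1R,3R)-1,3-dimethyl-2-methylidenecyclohexyl]propanal | C=C1[C@H](C)CCC[C@]1(C)CCC=O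
F8 | step 5 | 4-[(1R,3R)-1,3-dimethyl-2-methylidenecyclohexyl]butan-2-ol | C=C1[C@H](C)CCC[C@]1(C)CCC(C)O
F9 | step 9 | diethyl 4-[(1R,3R)-1,3-dimethyl-2-methylidenecyclohexyl]but-1-en-2-yl phosphate | C=C1[C@H](C)CCC[C@]1(C)CCC(=C)OP(=O)(OCC)OCC
F10 | step 9 | (1R,3R)-1-(but-3-yn-1-yl)-1,3-dimethyl-2-methylidenecyclohexane | C=C1[C@H](C)CCC[C@]1(C)CCC#C
F11 | step 9 | [(1E)-4-[(1R,3R)-1,3-dimethyl-2-methylidenecyclohexyl]-2-methylbut-1-en-1-yl]dimethylalumane | C=C1[C@H](C)CCC[C@]1(C)CC/C(C)=C/[Al](C)C
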